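The data come from a simulation on assumed constants; the scatter is artificial.

Time is the first thing to watch. The highest maple reading of left-handed product is 13.6% at 0.500 min, and the last is 12.4% at 3.00 min, so a reading near the highest one stands above the late one.

| setting | maple | cedar | north-east | west | south-west | north-west | east |
|---|---|---|---|---|---|---|---|
| left-handed substrate | 1 M | 1 M | 1.0 M | 1.0 M | 1.0 M | 1.0 M | 1.0 M |
| right-handed substrate | 1 M | 1 M | 1.0 M | 1.0 M | 1.0 M | 1.0 M | 1.0 M |
| partner | 0.49 M | 1.8 M | 1.20 M | 2.50 M | 1.50 M | 0.600 M | 0.800 M |
| remark | run made earlier | run made earlier |  |  |  |  |  |
| time |  |  | 4.0 min | 4.0 min | 4.0 min | 4.0 min | 4.0 min |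

| run | time / min | left-handed product / % | left-handed substrate / % |
|---|---|---|---|
| maple | 0.200 | 12.1 | 40.3 |
| maple | 0.500 | 13.6 | 38.5 |
| maple | 1.00 | 13.5 | 37.2 |
| maple | 1.50 | 13.3 | 38.0 |
| maple | 2.00 | 12.7 | 38.7 |
| maple | 3.00 | 12.4 | 38.0 |
| cedar | 0.200 | 34.8 | 21.0 |
| cedar | 0.500 | 42.1 | 14.8 |
| cedar | 1.00 | 43.7 | 11.3 |
| cedar | 1.50 | 42.3 | 10.0 |
| cedar | 2.00 | 41.0 | 10.7 |
| cedar | 3.00 | 41.0 | 10.3 |

(scatter of a reading: 0.5 percentage points)

- partner is single-handed; left-handed substrate and right-handed substrate are mirror images of each other, charged as a racemate, each of them at the stated concentration
- the handed part of partner does not stay in what it makes, so the products of the two hands are mirror images too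

* ranking by amount of left-handed product, in percent of the left-handed substrate and right-handed substrate together charged, from high to low, at 4.0 min (north-east / west / south-west / north-west / east)
* the amount of left-handed product, in percent of the left-handed substrate and right-handed substrate together charged of the flask you put first, at 4.0 min
* the amount of left-handed product, in percent of the left-handed substrate and right-handed substrate together charged of the flask you put last, at 4.0 min

North-west looks nearly the same as maple: among the charges the partner differs, 0.600 M against 0.49 M. Both charge less partner than the two substrates together, so partner is the limiting reagent there. I count one product per partner and take the mirror-image products to end even, so each hand takes half: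

ceiling = (partner charged / both substrates charged) / 2

For north-west this gives a ceiling on left-handed product once the hands are even, as a fraction of the charge, of 15.0%. The asked time comes later than the last maple reading, so I expect the hands to be even by then.

The readings test the rule:

maple: ceiling 12.2%, reading 12.4%
cedar: ceiling 45.0%, reading 41.0%

Maple agrees within the scatter of 0.5 percentage points. Cedar falls short by 4 points, so I suspect that some partner in cedar goes elsewhere, and I read the ceilings of the richer flasks as upper bounds. West charges more partner than the two substrates together, so I cap it at 50.0%. My order follows the partner charged, with north-west last at 15.0%.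

The forecast, which holds that “each flask should be nearly racemic and at equilibrium”, gives west > south-west > north-east > east > north-west, with 47% against my 50.0% and 14.8% against my 15.0%.

The flasks give west > south-west > north-east > east > north-west, with 49.5% in west and 14.7% in north-west.

    partner + left-handed substrate → left-handed product (k = 0.0990 /M/s)
    partner + right-handed substrate → right-handed product (k = 0.0550 /M/s)
    left-handed substrate ⇌ right-handed substrate (k = 0.120 /s)
    2 partner → self-condensation product (k = 0.00790 /M/s)
    left-handed product ⇌ right-handed product (k = 0.00670 /s)

North-west stands at 14.7% against the ceiling of 15.0%, with its partner down to 0% of its charge. The same flask with partner held at its charge gives 50.7% instead of 14.7%, so the falling level of partner is the largest single effect on its left-handed product, worth 36 points. For the neighbour of north-west charged with 1.0 M of partner, the ceiling scales to 25.0%, and that flask holds 23.8%.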